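**Strategy.** Everything rests on cutting the Cq–CH3 bond of the acyclic quaternary carbon (Cq), which hangs on ring carbon C1 next to C2 of the cyclohexene. Turning the first homogeranyl carbon into a carbonyl and putting an oxygen on C2 ties Cq into a five-membered lactone cis-fused to the six-membered ring along C1–C2. In one operation, methylation of that lactone enolate on its convex face sets the Cq stereocentre from the carvone-derived centres C1 and C6. The precursor is the cis-fused lactone that already carries the (S)-4-methylhex-5-enyl chain on its α-carbon. Afterwards the carbonyl is grown into the homogeranyl chain and the C2 oxygen is used to move the ring alkene to C2=C3.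

Key step: step 12

Ring numbering used below: C1 carries Cq, C2 is its neighbour (oxygen-bearing until step 18), C3 carries the ring methyl, C6 carries the isopropenyl group.
Remark on the chemistry: the mono-alkylated lactone is drawn with its side chain on the convex face (anti to the cyclohexene ring), as enolate alkylation of the parent lactone should deliver it. This α-carbon becomes planar in the enolate of the key step, so either α-epimer would lead to the same product.

Step 1
Reactants: 1 (S)-3,7-dimethylocta-1,6-diene ((S)-β-citronellene)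
Product: 2 2,2-dimethyl-3-[(3S)-3-methylpent-4-en-1-yl]oxirane (both epimers at the oxirane CH)
Conditions: mCPBA (1.0 equiv), CH2Cl2, 0 °C
Reagents that add atoms: mCPBA (3-chloroperoxybenzoic acid), O=C(OO)c1cccc(Cl)c1
Why: Prilezhaev epoxidation, in which the electrophilic peracid should take the electron-rich trisubstituted alkene and leave the monosubstituted vinyl group and the C3 stereocentre alone.

Step 2
Reactants: 2 2,2-dimethyl-3-[(3S)-3-methylpent-4-en-1-yl]oxirane
Product: 4 (S)-4-methylhex-5-enal, via diol 3 (not isolated)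
Conditions: H5IO6 (1.1 equiv), THF/H2O, 0 °C → rt
Reagents that add atoms: none
Why: acid-mediated epoxide hydration followed by periodate glycol cleavage (Malaprade reaction) should cut only the oxygenated C–C bond, the vinyl group and the stereocentre being inert.

Step 3
Reactants: 4 (S)-4-methylhex-5-enal
Product: 5 (S)-4-methylhex-5-en-1-ol
Conditions: NaBH4, MeOH, 0 °C
Reagents that add atoms: none
Why: borohydride reduction of an aldehyde, which does not touch the alkene or the remote stereocentre.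

Step 4
Reactants: 5 (S)-4-methylhex-5-en-1-ol
Product: 6 (S)-6-iodo-3-methylhex-1-ene
Conditions: I2, PPh3, imidazole, CH2Cl2, 0 °C → rt
Reagents that add atoms: iodine, II
Why: Appel-type iodination of an unhindered primary alcohol by SN2 displacement of the oxyphosphonium group, remote from the stereocentre.

Step 5
Reactants: 7 5-bromo-2-methylpent-2-ene
Product: 8 6-methylhept-5-en-1-yne
Conditions: lithium acetylide–ethylenediamine complex (LiC≡CH·H2NCH2CH2NH2), DMSO, 10 °C → rt
Reagents that add atoms: lithium acetylide–ethylenediamine complex, [Li+].[C-]#C.NCCN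
Why: SN2 alkynylation of a primary bromide by the acetylide in a dipolar aprotic solvent.

Step 6
Reactants: 8 6-methylhept-5-en-1-yne
Product: 10 (E)-1-iodo-2,6-dimethylhepta-1,5-diene, via alkenylalane 9 (not isolated)
Conditions: Al(CH3)3 (2 equiv), (C5H5)2ZrCl2 (0.2 equiv), CH2Cl2, 0 °C → rt; then I2, THF, −30 → 0 °C
Reagents that add atoms: trimethylaluminium, C[Al](C)C; iodine, II
Why: zirconium-catalysed carboalumination (Negishi carboalumination) adds CH3 and Al syn across the terminal alkyne with Al at the terminus, and iodinolysis with retention should give the E-iodide, the trisubstituted alkene being inert.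

Step 7
Reactants: 11 (S)-carvone; 12 methyl bromoacetate
Product: 14 methyl 2-[(1R,6S)-3-methyl-2-oxo-6-(prop-1-en-2-yl)cyclohex-3-en-1-yl]acetate (acetate arm trans to isopropenyl), via lithium dienolate 13 (not isolated)
Conditions: LiN(i-Pr)2, THF, −78 °C; then BrCH2CO2CH3, −78 → −20 °C
Reagents that add atoms: none
Why: kinetic deprotonation at the α'-CH2 gives the cross-conjugated dienolate, whose SN2 alkylation should occur anti to the adjacent isopropenyl group and so set C1 trans to C6 (also the more stable arrangement).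

Step 8
Reactants: 14 methyl 2-[(1R,6S)-3-methyl-2-oxo-6-(prop-1-en-2-yl)cyclohex-3-en-1-yl]acetate
Product: 15 methyl 2-[(1R,2S,6S)-2-hydroxy-3-methyl-6-(prop-1-en-2-yl)cyclohex-3-en-1-yl]acetate (OH trans to the acetate arm)
Conditions: NaBH4, CeCl3·7H2O, MeOH, −78 → 0 °C
Reagents that add atoms: none
Why: Luche reduction is 1,2-selective and spares the ester, and axial hydride attack on the half-chair with both substituents equatorial should give the pseudo-equatorial C2 alcohol trans to the C1 arm, which step 10 inverts.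

Step 9
Reactants: 15 methyl 2-[(1R,2S,6S)-2-hydroxy-3-methyl-6-(prop-1-en-2-yl)cyclohex-3-en-1-yl]acetate
Product: 16 2-[(1R,2S,6S)-2-hydroxy-3-methyl-6-(prop-1-en-2-yl)cyclohex-3-en-1-yl]acetic acid
Conditions: LiOH·H2O, THF/H2O, 0 °C → rt; then 1 M HCl to pH 4, 0 °C
Reagents that add atoms: lithium hydroxide, [Li+].[OH-]
Why: saponification of an unhindered methyl ester, with cold and brief acidification so that the allylic alcohol and the isopropenyl group are not ionised.

Step 10
Reactants: 16 2-[(1R,2S,6S)-2-hydroxy-3-methyl-6-(prop-1-en-2-yl)cyclohex-3-en-1-yl]acetic acid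
Product: 18 (3aR,4S,7aR)-7-methyl-4-(prop-1-en-2-yl)-3a,4,5,7a-tetrahydro-1-benzofuran-2(3H)-one (cis-fused lactone), via oxyphosphonium carboxylate 17 (not isolated)
Conditions: PPh3, DIAD, THF (high dilution), 0 °C → rt
Reagents that add atoms: none
Why: Mitsunobu lactonisation, in which the C2 hydroxyl is activated as its oxyphosphonium group and displaced by the tethered carboxylate (5-exo-tet, SN2) with inversion, so the trans alcohol should close to the cis-fused lactone.

Step 11
Reactants: 18 (3aR,4S,7aR)-7-methyl-4-(prop-1-en-2-yl)-3a,4,5,7a-tetrahydro-1-benzofuran-2(3H)-one; 6 (S)-6-iodo-3-methylhex-1-ene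
Product: 20 (3S,3aS,4S,7aR)-7-methyl-3-[(4S)-4-methylhex-5-en-1-yl]-4-(prop-1-en-2-yl)-3a,4,5,7a-tetrahydro-1-benzofuran-2(3H)-one, via lithium enolate 19 (not isolated)
Conditions: LiN(i-Pr)2, THF, −78 °C; then 6, DMPU, −78 → −20 °C
Reagents that add atoms: none
Why: lactone enolate alkylation (SN2) by a primary iodide, expected on the convex face so that the chain lies anti to the cyclohexene ring, although this α-centre is erased again in step 12.

Step 12
Reactants: 20 (3S,3aS,4S,7aR)-7-methyl-3-[(4S)-4-methylhex-5-en-1-yl]-4-(prop-1-en-2-yl)-3a,4,5,7a-tetrahydro-1-benzofuran-2(3H)-one; 21 iodomethane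
Product: 23 (3R,3aS,4S,7aR)-3,7-dimethyl-3-[(4S)-4-methylhex-5-en-1-yl]-4-(prop-1-en-2-yl)-3a,4,5,7a-tetrahydro-1-benzofuran-2(3H)-one, via lithium enolate 22 (not isolated)
Conditions: LiN(i-Pr)2 (1.3 equiv), THF, −78 °C; then CH3I (3 equiv), DMPU, −78 → −40 °C
Reagents that add atoms: none
Why: LiN(i-Pr)2 removes the single α-hydrogen to give the planar, fully substituted lithium enolate 22, which displaces iodide from iodomethane in an SN2 enolate alkylation that forms the Cq–CH3 bond and closes no ring. The closest known reaction type is the alkylation of cis-fused bicyclic γ-lactone enolates, which accept the electrophile anti to the ring-fusion substituent. The new stereocentre Cq is controlled by the cis C1–C2 ring fusion: the cyclohexene ring (C6 with its isopropenyl group, and C3) folds over the concave face, so methyl should enter on the face that carries the C1 hydrogen. The step needs facial selectivity and C- rather than O-alkylation; the rigid bicycle should secure the first and the small, soft electrophile the second. Because the chain is attached before the methyl group, methyl ends up cis to H–C1 and the chain cis to C6, which is the target configuration once the carbonyl becomes the first homogeranyl carbon.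

Step 13
Reactants: 23 (3R,3aS,4S,7aR)-3,7-dimethyl-3-[(4S)-4-methylhex-5-en-1-yl]-4-(prop-1-en-2-yl)-3a,4,5,7a-tetrahydro-1-benzofuran-2(3H)-one
Product: 24 (3R,3aS,4S,7aR)-3,7-dimethyl-3-[(4S)-4-methylhex-5-en-1-yl]-4-(prop-1-en-2-yl)-2,3,3a,4,5,7a-hexahydro-1-benzofuran-2-ol (lactol; both anomers)
Conditions: i-Bu2AlH (1.2 equiv), CH2Cl2, −78 °C
Reagents that add atoms: none
Why: partial reduction of a lactone with i-Bu2AlH, where the aluminium hemiacetal persists at −78 °C and the quaternary α-carbon shields the carbonyl from over-reduction.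

Step 14
Reactants: 24 lactol (3R,3aS,4S,7aR)-3,7-dimethyl-3-[(4S)-4-methylhex-5-en-1-yl]-4-(prop-1-en-2-yl)-2,3,3a,4,5,7a-hexahydro-1-benzofuran-2-ol
Product: 26 (4S,4aS,5S,8aR)-4,8-dimethyl-4-[(4S)-4-methylhex-5-en-1-yl]-5-(prop-1-en-2-yl)-3,4,4a,5,6,8a-hexahydro-2H-chromen-2-ol (six-membered lactol; both anomers), via enol ether 25 (not isolated)
Conditions: Ph3P(CH2OCH3)Cl, KN(SiMe3)2 (excess), THF, 0 °C → rt; then 1 M HCl, THF, 0 °C → rt
Reagents that add atoms: (methoxymethyl)triphenylphosphonium chloride, COC[P+](c1ccccc1)(c1ccccc1)c1ccccc1.[Cl-]; water, O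
Why: Wittig methoxymethylenation of the open hydroxy-aldehyde form of the lactol followed by enol ether hydrolysis adds one carbon, the new aldehyde is captured by the C2 hydroxyl as a six-membered lactol, and Cq has no α-hydrogen that could epimerise.

Step 15
Reactants: 26 (4S,4aS,5S,8aR)-4,8-dimethyl-4-[(4S)-4-methylhex-5-en-1-yl]-5-(prop-1-en-2-yl)-3,4,4a,5,6,8a-hexahydro-2H-chromen-2-ol
Product: 27 (3S,7S)-3-[(1S,2R,6S)-2-hydroxy-3-methyl-6-(prop-1-en-2-yl)cyclohex-3-en-1-yl]-3,7-dimethylnon-8-en-1-ol (diol)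
Conditions: NaBH4, MeOH/THF, 0 °C → rt
Reagents that add atoms: none
Why: borohydride reduction of a lactol through its open aldehyde tautomer gives the primary alcohol and leaves every stereocentre untouched.

Step 16
Reactants: 27 (3S,7S)-3-[(1S,2R,6S)-2-hydroxy-3-methyl-6-(prop-1-en-2-yl)cyclohex-3-en-1-yl]-3,7-dimethylnon-8-en-1-ol
Product: 28 (5S,6S)-6-[(3S,7S)-1-hydroxy-3,7-dimethylnon-8-en-3-yl]-2-methyl-5-(prop-1-en-2-yl)cyclohex-2-en-1-one (hydroxy enone)
Conditions: MnO2 (activated, excess), CH2Cl2, rt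
Reagents that add atoms: none
Why: allylic oxidation with MnO2 should take only the allylic C2 alcohol and not the saturated primary one, and the C1 centre next to the new ketone already holds its favoured trans arrangement.

Step 17
Reactants: 28 (5S,6S)-6-[(3S,7S)-1-hydroxy-3,7-dimethylnon-8-en-3-yl]-2-methyl-5-(prop-1-en-2-yl)cyclohex-2-en-1-one
Product: 29 tosylhydrazone of 28 (C2=N–NH–SO2C6H4CH3)
Conditions: TsNHNH2, EtOH, 50 °C
Reagents that add atoms: 4-methylbenzenesulfonohydrazide, Cc1ccc(cc1)S(=O)(=O)NN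
Why: condensation of a ketone with a sulfonyl hydrazide under near-neutral conditions that do not epimerise C1 or disturb the alkenes.

Step 18
Reactants: 29 tosylhydrazone of 28
Product: 32 (3S,7S)-3,7-dimethyl-3-[(1S,6S)-3-methyl-6-(prop-1-en-2-yl)cyclohex-2-en-1-yl]non-8-en-1-ol, via borylated allylic tosylhydrazine 30 (not isolated), via allylic diazene 31 (not isolated)
Conditions: catecholborane (3 equiv; the hydroxyl group takes up one), CHCl3, 0 °C; then NaOAc·3H2O, 60 °C
Reagents that add atoms: none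
Why: reduction of the conjugated tosylhydrazone with catecholborane, loss of sulfinate to the allylic diazene and retro-ene loss of N2 (tosylhydrazone reduction with alkene transposition) should deliver hydrogen to C4 and place the alkene at C2=C3 without creating a stereocentre.

Step 19
Reactants: 32 (3S,7S)-3,7-dimethyl-3-[(1S,6S)-3-methyl-6-(prop-1-en-2-yl)cyclohex-2-en-1-yl]non-8-en-1-ol
Product: 33 (3S,7S)-9-iodo-3,7-dimethyl-7-[(1S,6S)-3-methyl-6-(prop-1-en-2-yl)cyclohex-2-en-1-yl]non-1-ene
Conditions: I2, PPh3, imidazole, CH2Cl2, 0 °C → rt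
Reagents that add atoms: iodine, II
Why: Appel-type iodination of the only hydroxyl group, a primary alcohol, by SN2 displacement.

Step 20
Reactants: 33 (3S,7S)-9-iodo-3,7-dimethyl-7-[(1S,6S)-3-methyl-6-(prop-1-en-2-yl)cyclohex-2-en-1-yl]non-1-ene; 10 (E)-1-iodo-2,6-dimethylhepta-1,5-diene
Product: 36 (3S,7S,10E)-3,7,11,15-tetramethyl-7-[(1S,6S)-3-methyl-6-(prop-1-en-2-yl)cyclohex-2-en-1-yl]hexadeca-1,10,14-triene (CNP0208273.1), via alkyllithium 34 (not isolated), via lithium borate 35 (not isolated)
Conditions: t-BuLi (2.1 equiv), Et2O, −78 °C; B-methoxy-9-BBN, THF, −78 °C → rt; then 10, PdCl2(dppf) (5 mol %), K3PO4 (3 M aq.), DMF, rt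
Reagents that add atoms: none
Why: B-alkyl Suzuki–Miyaura coupling in which iodine–lithium exchange and capture as the 9-BBN borate supply the alkyl partner without any hydroboration (which the three other alkenes would not survive), and transmetalation and reductive elimination on palladium keep the E geometry of the alkenyl iodide.

**Compound list**

1 | (S)-3,7-dimethylocta-1,6-diene ((S)-β-citronellene) | C=C[C@@H](C)CCC=C(C)C | starting material
2 | 2,2-dimethyl-3-[(3S)-3-methylpent-4-en-1-yl]oxirane (both epimers at the oxirane CH) | C=C[C@@H](C)CCC1OC1(C)C | intermediate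
3 | (6S)-2,6-dimethyloct-7-ene-2,3-diol (both epimers at C3) | C=C[C@@H](C)CCC(O)C(C)(C)O | intermediate (not isolated)
4 | (S)-4-methylhex-5-enal | C=C[C@@H](C)CCC=O | intermediate
5 | (S)-4-methylhex-5-en-1-ol | C=C[C@@H](C)CCCO | intermediate
6 | (S)-6-iodo-3-methylhex-1-ene | C=C[C@@H](C)CCCI | intermediate
7 | 5-bromo-2-methylpent-2-ene | CC(C)=CCCBr | starting material
8 | 6-methylhept-5-en-1-yne | CC(C)=CCCC#C | intermediate
9 | [(1E)-2,6-dimethylhepta-1,5-dien-1-yl]dimethylalane | CC(C)=CCC/C(C)=C/[Al](C)C | intermediate (not isolated)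
10 | (E)-1-iodo-2,6-dimethylhepta-1,5-diene | CC(C)=CCC/C(C)=C/I | intermediate
11 | (S)-carvone, (5S)-2-methyl-5-(prop-1-en-2-yl)cyclohex-2-en-1-one | CC1=CC[C@H](C(C)=C)CC1=O | starting material
12 | methyl bromoacetate | COC(=O)CBr | starting material
13 | lithium (3S)-6-methyl-3-(prop-1-en-2-yl)cyclohexa-1,5-dien-1-olate (kinetic dienolate of 11) | CC1=CC[C@H](C(C)=C)C=C1O[Li] | intermediate (not isolated)
14 | methyl 2-[(1R,6S)-3-methyl-2-oxo-6-(prop-1-en-2-yl)cyclohex-3-en-1-yl]acetate | COC(=O)C[C@H]1C(=O)C(C)=CC[C@@H]1C(C)=C | intermediate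
15 | methyl 2-[(1R,2S,6S)-2-hydroxy-3-methyl-6-(prop-1-en-2-yl)cyclohex-3-en-1-yl]acetate | COC(=O)C[C@H]1[C@H](O)C(C)=CC[C@@H]1C(C)=C | intermediate
16 | 2-[(1R,2S,6S)-2-hydroxy-3-methyl-6-(prop-1-en-2-yl)cyclohex-3-en-1-yl]acetic acid | OC(=O)C[C@H]1[C@H](O)C(C)=CC[C@@H]1C(C)=C | intermediate
17 | oxyphosphonium carboxylate of 16 (C2–O–PPh3 cation, carboxylate anion) | [O-]C(=O)C[C@H]1[C@H](O[P+](c2ccccc2)(c2ccccc2)c2ccccc2)C(C)=CC[C@@H]1C(C)=C | intermediate (not isolated)
18 | (3aR,4S,7aR)-7-methyl-4-(prop-1-en-2-yl)-3a,4,5,7a-tetrahydro-1-benzofuran-2(3H)-one (cis-fused lactone) | C1C(=O)O[C@H]2C(C)=CC[C@H](C(=C)C)[C@@H]12 | intermediate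
19 | lithium enolate of lactone 18 | C1=C(O[Li])O[C@H]2C(C)=CC[C@H](C(=C)C)[C@@H]12 | intermediate (not isolated)
20 | (3S,3aS,4S,7aR)-7-methyl-3-[(4S)-4-methylhex-5-en-1-yl]-4-(prop-1-en-2-yl)-3a,4,5,7a-tetrahydro-1-benzofuran-2(3H)-one (chain on the convex face) | C=C[C@@H](C)CCC[C@@H]1C(=O)O[C@H]2C(C)=CC[C@H](C(=C)C)[C@@H]12 | intermediate
21 | iodomethane | CI | starting material
22 | lithium enolate of lactone 20 (α-carbon planar) | C=C[C@@H](C)CCCC1=C(O[Li])O[C@H]2C(C)=CC[C@H](C(=C)C)[C@@H]12 | intermediate (not isolated)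
23 | (3R,3aS,4S,7aR)-3,7-dimethyl-3-[(4S)-4-methylhex-5-en-1-yl]-4-(prop-1-en-2-yl)-3a,4,5,7a-tetrahydro-1-benzofuran-2(3H)-one (methyl cis to H–C1) | C=C[C@@H](C)CCC[C@@]1(C)C(=O)O[C@H]2C(C)=CC[C@H](C(=C)C)[C@@H]12 | intermediate
24 | (3R,3aS,4S,7aR)-3,7-dimethyl-3-[(4S)-4-methylhex-5-en-1-yl]-4-(prop-1-en-2-yl)-2,3,3a,4,5,7a-hexahydro-1-benzofuran-2-ol (both anomers) | C=C[C@@H](C)CCC[C@@]1(C)C(O)O[C@H]2C(C)=CC[C@H](C(=C)C)[C@@H]12 | intermediate
25 | (1R,5S,6S)-6-[(3S,7S)-1-methoxy-3,7-dimethylnona-1,8-dien-3-yl]-2-methyl-5-(prop-1-en-2-yl)cyclohex-2-en-1-ol (E/Z mixture at the enol ether) | C=C[C@@H](C)CCC[C@@](C)(C=COC)[C@H]1[C@@H](O)C(C)=CC[C@@H]1C(=C)C | intermediate (not isolated)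
26 | (4S,4aS,5S,8aR)-4,8-dimethyl-4-[(4S)-4-methylhex-5-en-1-yl]-5-(prop-1-en-2-yl)-3,4,4a,5,6,8a-hexahydro-2H-chromen-2-ol (both anomers) | C=C[C@@H](C)CCC[C@@]1(C)CC(O)O[C@H]2C(C)=CC[C@H](C(=C)C)[C@@H]12 | intermediate
27 | (3S,7S)-3-[(1S,2R,6S)-2-hydroxy-3-methyl-6-(prop-1-en-2-yl)cyclohex-3-en-1-yl]-3,7-dimethylnon-8-en-1-ol | C=C[C@@H](C)CCC[C@@](C)(CCO)[C@H]1[C@@H](O)C(C)=CC[C@@H]1C(=C)C | intermediate
28 | (5S,6S)-6-[(3S,7S)-1-hydroxy-3,7-dimethylnon-8-en-3-yl]-2-methyl-5-(prop-1-en-2-yl)cyclohex-2-en-1-one | C=C[C@@H](C)CCC[C@@](C)(CCO)[C@H]1C(=O)C(C)=CC[C@@H]1C(=C)C | intermediate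
29 | tosylhydrazone of 28 (C=N geometry not defined) | C=C[C@@H](C)CCC[C@@](C)(CCO)[C@H]1C(=NNS(=O)(=O)c2ccc(C)cc2)C(C)=CC[C@@H]1C(=C)C | intermediate
30 | allylic N-tosylhydrazine from 29, N- and O-bound to catecholboryl groups (C2 configuration immaterial) | C=C[C@@H](C)CCC[C@@](C)(CCOB2Oc3ccccc3O2)[C@H]1C(N(B2Oc3ccccc3O2)NS(=O)(=O)c2ccc(C)cc2)C(C)=CC[C@@H]1C(=C)C | intermediate (not isolated)
31 | allylic diazene (C2–N=NH, C3=C4; C2 configuration immaterial) | C=C[C@@H](C)CCC[C@@](C)(CCO)[C@H]1C(N=N)C(C)=CC[C@@H]1C(=C)C | intermediate (not isolated)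
32 | (3S,7S)-3,7-dimethyl-3-[(1S,6S)-3-methyl-6-(prop-1-en-2-yl)cyclohex-2-en-1-yl]non-8-en-1-ol | C=C[C@@H](C)CCC[C@@](C)(CCO)[C@H]1C=C(C)CC[C@@H]1C(=C)C | intermediate
33 | (3S,7S)-9-iodo-3,7-dimethyl-7-[(1S,6S)-3-methyl-6-(prop-1-en-2-yl)cyclohex-2-en-1-yl]non-1-ene | C=C[C@@H](C)CCC[C@@](C)(CCI)[C@H]1C=C(C)CC[C@@H]1C(=C)C | intermediate
34 | primary alkyllithium from 33 (Li in place of I) | C=C[C@@H](C)CCC[C@@](C)(CC[Li])[C@H]1C=C(C)CC[C@@H]1C(=C)C | intermediate (not isolated)
35 | lithium B-alkyl-B-methoxy-9-borabicyclo[3.3.1]nonane borate from 34 | C=C[C@@H](C)CCC[C@@](C)(CC[B-]2(OC)C3CCCC2CCC3)[C@H]1C=C(C)CC[C@@H]1C(=C)C.[Li+] | intermediate (not isolated)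
36 | (3S,7S,10E)-3,7,11,15-tetramethyl-7-[(1S,6S)-3-methyl-6-(prop-1-en-2-yl)cyclohex-2-en-1-yl]hexadeca-1,10,14-triene (CNP0208273.1) | C=C[C@@H](C)CCC[C@@](C)(CC/C=C(\C)CCC=C(C)C)[C@H]1C=C(C)CC[C@@H]1C(=C)C | target

**Totals.** Total step count: 20. Longest linear sequence: 14 steps (steps 7–20 from (S)-carvone; the citronellene branch, steps 1–4 followed by 11–20, is equally long).

**Steps most likely to fail**

1. Step 12. The C–C bond formation at the crowded, fully substituted enolate carbon may be slow, so that proton return or O-methylation competes, and part of the electrophile may reach the concave face. The fallback sets out from 20 and comes back at 23, bringing the carbon in at a higher oxidation level. Enolate 22 is generated as before and quenched with monomeric formaldehyde gas (aldol addition, convex face) to give the hydroxymethyl lactone F1; any Cq epimer should be easier to remove at this alcohol stage. Dess–Martin oxidation then gives the formyl lactone F2 and condensation with TsNHNH2 gives the tosylhydrazone F3. Catecholborane followed by NaOAc·3H2O (tosylhydrazone deoxygenation) turns the CH=N–NHTs group into CH3 and delivers 23.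

2. Step 14. The hindered five-membered lactol may not open to its hydroxy aldehyde, and the short-lived ylide may decay before it attacks the neopentyl-type carbonyl. The fallback sets out from 23 and comes back at 26, using a free, protected aldehyde. LiAlH4 reduces the lactone to the diol F4 and Et3SiOTf/2,6-lutidine gives the bis(triethylsilyl) ether F5. Swern oxidation, which converts a primary triethylsilyl ether directly into the aldehyde while the secondary one stays, gives the silyloxy aldehyde F6. Wittig reaction with Ph3P=CHOCH3 then gives the enol ether F7, and aqueous HCl in THF cleaves the silyl ether and the enol ether together, closing to lactol 26.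

3. Step 10. Activation of the carboxylic acid instead of the alcohol may lead to closure with retention or to oligomers, and the activated allylic alcohol may eliminate to a diene. The fallback sets out from 15 and comes back at 18, separating inversion from ring closure. Intermolecular Mitsunobu reaction of 15 with 4-nitrobenzoic acid (PPh3, DIAD) gives the inverted 4-nitrobenzoate F8. Methanolysis with K2CO3/MeOH frees the cis hydroxy ester F9, which should lactonise on mildly acidic work-up to 18.

**Further compounds**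

F1 | step 12 | (3R,3aS,4S,7aR)-3-(hydroxymethyl)-7-methyl-3-[(4S)-4-methylhex-5-en-1-yl]-4-(prop-1-en-2-yl)-3a,4,5,7a-tetrahydro-1-benzofuran-2(3H)-one (CH2OH in the place of the methyl group of 23) | C=C[C@@H](C)CCC[C@@]1(CO)C(=O)O[C@H]2C(C)=CC[C@H](C(=C)C)[C@@H]12
F2 | step 12 | formyl lactone (CHO in the place of the methyl group of 23) | C=C[C@@H](C)CCC[C@@]1(C=O)C(=O)O[C@H]2C(C)=CC[C@H](C(=C)C)[C@@H]12
F3 | step 12 | tosylhydrazone of formyl lactone F2 | C=C[C@@H](C)CCC[C@@]1(C=NNS(=O)(=O)c3ccc(C)cc3)C(=O)O[C@H]2C(C)=CC[C@H](C(=C)C)[C@@H]12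
F4 | step 14 | diol from reduction of 23 (Cq–CH2OH and C2–OH cis to the C1 substituent) | C=C[C@@H](C)CCC[C@@](C)(CO)[C@H]1[C@@H](O)C(C)=CC[C@@H]1C(=C)C
F5 | step 14 | bis(triethylsilyl) ether of F4 | C=C[C@@H](C)CCC[C@@](C)(CO[Si](CC)(CC)CC)[C@H]1[C@@H](O[Si](CC)(CC)CC)C(C)=CC[C@@H]1C(=C)C
F6 | step 14 | aldehyde Cq–CHO with C2–OSiEt3 | C=C[C@@H](C)CCC[C@@](C)(C=O)[C@H]1[C@@H](O[Si](CC)(CC)CC)C(C)=CC[C@@H]1C(=C)C
F7 | step 14 | enol ether Cq–CH=CH–OCH3 with C2–OSiEt3 (E/Z mixture) | C=C[C@@H](C)CCC[C@@](C)(C=COC)[C@H]1[C@@H](O[Si](CC)(CC)CC)C(C)=CC[C@@H]1C(=C)C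
F8 | step 10 | methyl 2-[(1R,2R,6S)-3-methyl-2-(4-nitrobenzoyloxy)-6-(prop-1-en-2-yl)cyclohex-3-en-1-yl]acetate (ester oxygen cis to the acetate arm) | COC(=O)C[C@H]1[C@@H](OC(=O)c2ccc(cc2)[N+](=O)[O-])C(C)=CC[C@@H]1C(C)=C
F9 | step 10 | methyl 2-[(1R,2R,6S)-2-hydroxy-3-methyl-6-(prop-1-en-2-yl)cyclohex-3-en-1-yl]acetate (OH cis to the acetate arm) | COC(=O)C[C@H]1[C@@H](O)C(C)=CC[C@@H]1C(C)=C
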